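The furofuran is disconnected at the ring-fusion bond C1–C5 and the ether bond C2–O3 (C1 = acetoxy bridgehead, C2 = ArCH on C1, O3, C4H2, C5 = CH bridgehead, C6 = second ArCH, O7, C8H2; ring A holds O3, ring B holds O7). Because C1 carries the acetate and C2 is benzylic, an enol acetate C1(OAc)=C2HAr can accept a C5 radical released from a terminal epoxide. One Cp2Ti(OTf)2/Zn-catalysed cascade then forms ring B with the quaternary C1 and lets the benzylic C2 radical close ring A on the titanium-bound O3. The precursor is the ether of an enantiopure aryl(oxiranyl)methanol with a (Z)-2-acetoxy-3-arylallyl group; only C6 is set beforehand.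

Key step: step 7

Remark on the chemistry: compounds 1, 5 and 7 are assumed to be bought as catalogue chemicals. Aryl stands for 4-(benzyloxy)-3-methoxyphenyl throughout.

Step 1
Reactants: 1 4-(benzyloxy)-3-methoxybenzaldehyde; 2 vinylmagnesium bromide
Product: 3 rac-1-[4-(benzyloxy)-3-methoxyphenyl]prop-2-en-1-ol
Conditions: THF, 0 °C; aq. NH4Cl
Reagents that add atoms: none
Why: Grignard 1,2-addition of a vinyl nucleophile to a non-enolisable aryl aldehyde; the new carbinol centre is racemic and is resolved in step 2.

Step 2
Reactants: 3 rac-1-[4-(benzyloxy)-3-methoxyphenyl]prop-2-en-1-ol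
Product: 4 (R)-[4-(benzyloxy)-3-methoxyphenyl][(S)-oxiran-2-yl]methanol (anti epoxy alcohol)
Conditions: Ti(OiPr)4 (0.2 equiv), D-(−)-diisopropyl tartrate (0.3 equiv), t-BuOOH (0.45 equiv), 4 Å molecular sieves, CH2Cl2, −20 °C
Reagents that add atoms: tert-butyl hydroperoxide, CC(C)(C)OO
Why: Sharpless kinetic resolution: with the D-tartrate ligand the (S)-enantiomer of 3 should be epoxidised much faster than the (R)-enantiomer and on the face that gives the anti (erythro) epoxy alcohol, so that C6 is obtained as (R) and the oxirane carbon as (S), while stopping below half conversion leaves (R)-3 to be removed by chromatography.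

Step 3
Reactants: 4 (R)-[4-(benzyloxy)-3-methoxyphenyl][(S)-oxiran-2-yl]methanol; 5 2-bromo-N-methoxy-N-methylacetamide
Product: 6 2-{(R)-[4-(benzyloxy)-3-methoxyphenyl][(S)-oxiran-2-yl]methoxy}-N-methoxy-N-methylacetamide
Conditions: NaH, THF, 0 °C; then 5, Bu4NI (cat.), 0 °C
Reagents that add atoms: none
Why: Williamson etherification, in which the sodium alkoxide of 4 displaces bromide from the activated α-bromo amide by an SN2 reaction that does not touch C6, the aprotic medium and low temperature keeping the alkoxide from epoxide migration (Payne rearrangement).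

Step 4
Reactants: 7 [4-(benzyloxy)-3-methoxyphenyl]methanol
Product: 8 1-(benzyloxy)-4-(chloromethyl)-2-methoxybenzene
Conditions: SOCl2, CH2Cl2, 0 °C; used at once
Reagents that add atoms: thionyl chloride, O=S(Cl)Cl
Why: Deoxychlorination of an electron-rich benzylic alcohol with thionyl chloride through the chlorosulfite, a standard conversion that the aryl benzyl ether tolerates.

Step 5
Reactants: 6 2-{(R)-[4-(benzyloxy)-3-methoxyphenyl][(S)-oxiran-2-yl]methoxy}-N-methoxy-N-methylacetamide; 8 1-(benzyloxy)-4-(chloromethyl)-2-methoxybenzene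
Product: 10 1-[4-(benzyloxy)-3-methoxyphenyl]-3-{(R)-[4-(benzyloxy)-3-methoxyphenyl][(S)-oxiran-2-yl]methoxy}propan-2-one, via benzylic Grignard reagent 9 (not isolated)
Conditions: 8, Mg turnings, THF, 0 °C (slow addition, dilute); then 6, THF, −78 → −20 °C; aq. NH4Cl
Reagents that add atoms: none
Why: Weinreb ketone synthesis with a benzylic Grignard reagent, in which the magnesium-chelated tetrahedral adduct stops the reaction at the ketone stage and, at low temperature, the amide is attacked far faster than the terminal epoxide.

Step 6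
Reactants: 10 1-[4-(benzyloxy)-3-methoxyphenyl]-3-{(R)-[4-(benzyloxy)-3-methoxyphenyl][(S)-oxiran-2-yl]methoxy}propan-2-one
Product: 11 (Z)-1-[4-(benzyloxy)-3-methoxyphenyl]-3-{(R)-[4-(benzyloxy)-3-methoxyphenyl][(S)-oxiran-2-yl]methoxy}prop-1-en-2-yl acetate
Conditions: KN(SiMe3)2 (1.05 equiv), THF, −78 °C; Ac2O, −78 → 0 °C
Reagents that add atoms: acetic anhydride, CC(=O)OC(C)=O
Why: O-Acylation of a potassium enolate, in which the benzylic α-protons are several pK units more acidic than the alkoxymethylene protons, the conjugated enolate places the aryl group cis to oxygen, and the anhydride traps it on oxygen to give the (Z)-enol acetate.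

Step 7
Reactants: 11 (Z)-1-[4-(benzyloxy)-3-methoxyphenyl]-3-{(R)-[4-(benzyloxy)-3-methoxyphenyl][(S)-oxiran-2-yl]methoxy}prop-1-en-2-yl acetate
Product: 12 (1S,2R,5R,6S)-2,6-bis[4-(benzyloxy)-3-methoxyphenyl]-3,7-dioxabicyclo[3.3.0]octan-1-yl acetate (di-O-benzyl-1-acetoxypinoresinol)
Conditions: Cp2Ti(OTf)2 (10 mol %), Zn dust (30 mol %), degassed THF, 40 °C, 11 added slowly
Reagents that add atoms: none
Why: Proposed new method: the trivalent titanium complex formed from Cp2Ti(OTf)2 and Zn should cleave the C5–O bond of the epoxide homolytically to a secondary C5 radical whose O3 stays on tetravalent titanium; this radical adds 5-exo-trig to C1 of the enol acetate (ring B, bond C1–C5), and the electron-rich benzylic C2 radical then displaces titanium from O3 by intramolecular homolytic substitution through a five-membered transition state (ring A, bond C2–O3), which returns trivalent titanium so that 11 is isomerised to 12 with catalytic metal. The closest known reaction type is the Cp2TiCl-mediated radical cyclisation of epoxy cinnamyl ethers to aryl tetrahydrofurans and furofurans, together with Cp2Ti-catalysed epoxide–alkene cyclisations that end by radical attack on the Ti–O bond; the enol acetate acceptor and the acetoxylated quaternary C1 are the new elements. Attack at the fully substituted C1 instead of 6-endo attack at C2 is secured by the aryl group on C2, which makes the 5-exo adduct a benzylic radical. C6 controls C5 and C1: in a chair-like transition state its aryl group lies pseudo-equatorial, the C4 arm on the planar C5 radical turns away from it, and C2 ends cis to C4, the only arrangement from which the cis-fused ring A can form. At C2 the aryl group should settle on the convex face, cis to the acetate, because the ring-closing transition state with the aryl group over the concave face is more crowded. A stoichiometric reductant is left out on purpose, since a C2–titanium species lying β to the C1 acetate would lose the acetate by elimination, a path that cannot turn over with little zinc.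

Step 8
Reactants: 12 (1S,2R,5R,6S)-2,6-bis[4-(benzyloxy)-3-methoxyphenyl]-3,7-dioxabicyclo[3.3.0]octan-1-yl acetate
Product: 13 (1S,2R,5R,6S)-2,6-bis(4-hydroxy-3-methoxyphenyl)-3,7-dioxabicyclo[3.3.0]octan-1-yl acetate (1-acetoxypinoresinol)
Conditions: H2 (1 atm), 10% Pd/C, EtOAc, rt, stopped after uptake of two equivalents
Reagents that add atoms: none
Why: Catalytic hydrogenolysis of aryl benzyl ethers, which in neutral ethyl acetate should be cleaved much faster than the secondary benzylic C–O bonds of the two rings, while the tertiary acetate and the four stereocentres are untouched.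

Compound list
1 | 4-(benzyloxy)-3-methoxybenzaldehyde | COc1cc(C=O)ccc1OCc1ccccc1 | starting material
2 | vinylmagnesium bromide | C=C[Mg]Br | starting material
3 | rac-1-[4-(benzyloxy)-3-methoxyphenyl]prop-2-en-1-ol | COc1cc(C(O)C=C)ccc1OCc1ccccc1 | intermediate
4 | (R)-[4-(benzyloxy)-3-methoxyphenyl][(S)-oxiran-2-yl]methanol | COc1cc([C@@H](O)[C@@H]2CO2)ccc1OCc1ccccc1 | intermediate
5 | 2-bromo-N-methoxy-N-methylacetamide | CON(C)C(=O)CBr | starting material
6 | 2-{(R)-[4-(benzyloxy)-3-methoxyphenyl][(S)-oxiran-2-yl]methoxy}-N-methoxy-N-methylacetamide | COc1cc([C@@H](OCC(=O)N(C)OC)[C@@H]2CO2)ccc1OCc1ccccc1 | intermediate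
7 | [4-(benzyloxy)-3-methoxyphenyl]methanol | COc1cc(CO)ccc1OCc1ccccc1 | starting material
8 | 1-(benzyloxy)-4-(chloromethyl)-2-methoxybenzene | COc1cc(CCl)ccc1OCc1ccccc1 | intermediate
9 | [4-(benzyloxy)-3-methoxybenzyl]magnesium chloride (not isolated) | COc1cc(C[Mg]Cl)ccc1OCc1ccccc1 | intermediate
10 | 1-[4-(benzyloxy)-3-methoxyphenyl]-3-{(R)-[4-(benzyloxy)-3-methoxyphenyl][(S)-oxiran-2-yl]methoxy}propan-2-one | COc1cc([C@@H](OCC(=O)Cc2ccc(OCc3ccccc3)c(OC)c2)[C@@H]2CO2)ccc1OCc1ccccc1 | intermediate
11 | (Z)-1-[4-(benzyloxy)-3-methoxyphenyl]-3-{(R)-[4-(benzyloxy)-3-methoxyphenyl][(S)-oxiran-2-yl]methoxy}prop-1-en-2-yl acetate | COc1cc([C@@H](OC/C(OC(C)=O)=C/c2ccc(OCc3ccccc3)c(OC)c2)[C@@H]2CO2)ccc1OCc1ccccc1 | intermediate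
12 | (1S,2R,5R,6S)-2,6-bis[4-(benzyloxy)-3-methoxyphenyl]-3,7-dioxabicyclo[3.3.0]octan-1-yl acetate | COc1cc([C@H]2OC[C@]3(OC(C)=O)[C@@H](c4ccc(OCc5ccccc5)c(OC)c4)OC[C@H]23)ccc1OCc1ccccc1 | intermediate
13 | (1S,2R,5R,6S)-2,6-bis(4-hydroxy-3-methoxyphenyl)-3,7-dioxabicyclo[3.3.0]octan-1-yl acetate, 1-acetoxypinoresinol | COc1cc([C@H]2OC[C@]3(OC(C)=O)[C@@H](c4ccc(O)c(OC)c4)OC[C@H]23)ccc1O | target

Total step count: 8. Longest linear sequence: 7 steps (1 → 3 → 4 → 6 → 10 → 11 → 12 → 13).

Steps most likely to fail

Step 7. Several processes could defeat the cascade. The C2 radical may be captured by trivalent titanium and the neighbouring acetate then lost by β-elimination. Addition of the C5 radical to the fully substituted enol carbon may be too slow, so that reductive deoxygenation of the epoxide wins. Addition through the wrong face would give a C4/C2-trans radical that cannot close ring A and stalls the catalyst. Ring A may close with the aryl group on the concave face at C2, and the acetyl group may migrate from C1 to the O3 alkoxide.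

The fallback uses known chemistry and introduces the acetate last. It sets out from 4 and comes back to the route at 12. O-Propargylation of 4 (NaH, propargyl bromide, THF) should give propargyl ether F1. Separately, 4-iodo-2-methoxyphenol, benzyl bromide and K2CO3 should give 1-(benzyloxy)-4-iodo-2-methoxybenzene F2. Sonogashira coupling of F1 with F2 (Pd(PPh3)2Cl2, CuI, Et3N, rt) should give aryl alkynyl ether F3. Stoichiometric Cp2TiCl, made from Cp2TiCl2 and Zn in THF at rt, then effects the known 5-exo-dig cyclisation of such epoxy propargyl ethers, the vinyl radical taking hydrogen from the solvent. This should convert F3 into benzylidene tetrahydrofuran methanol F4, with the C6 aryl group trans to C4. OsO4/NMO should dihydroxylate the exocyclic alkene of F4 from the face away from C4 to give triol F5. A catalytic amount of camphorsulfonic acid ionises the electron-rich benzylic carbinol of F5 and O3 closes ring A, the customary cyclodehydration to furofurans, giving di-O-benzyl-1-hydroxypinoresinol F6. Ac2O, DMAP and Et3N then acetylate the tertiary alcohol of F6 to 12.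

Step 2. The electron-rich aryl vinyl carbinol may ionise or undergo allylic transposition, and the epoxy alcohol may be opened on the Lewis-acidic Ti(OiPr)4–tartrate complex. Epoxidation of the monosubstituted alkene is also slow, so the enantiomers may be discriminated incompletely. The fallback sets out from 3 and comes back at 4. Lipase resolution (immobilised Candida antarctica lipase B, vinyl acetate, MTBE, rt) should acylate the (R)-enantiomer to (R)-allylic acetate F8 and leave (S)-allylic alcohol F7. Hydroxyl-directed epoxidation of F7 with VO(acac)2 and t-BuOOH should then give 4 together with its oxirane epimer F9. Both epimers converge in step 7 because C5 becomes a planar radical.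

Step 5. Wurtz-type homocoupling may compete while the electron-rich benzylic chloride is converted into the organomagnesium, and the epoxide may be opened by the organomagnesium or by MgCl2. One step earlier, the alkoxide of 4 may also undergo epoxide migration. The fallback bypasses steps 3 and 5; it sets out from 4 and comes back at 10. Commercial [4-(benzyloxy)-3-methoxyphenyl]acetic acid is converted with (COCl)2 into acid chloride F10 and then with (trimethylsilyl)diazomethane into diazoketone F11. Rh2(OAc)4-catalysed O–H insertion, with F11 added slowly to 4 in CH2Cl2, should give ketone 10 directly.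

Further compounds
F1 | step 7 | 1-(benzyloxy)-2-methoxy-4-{(R)-[(S)-oxiran-2-yl](prop-2-yn-1-yloxy)methyl}benzene | COc1cc([C@@H](OCC#C)[C@@H]2CO2)ccc1OCc1ccccc1
F2 | step 7 | 1-(benzyloxy)-4-iodo-2-methoxybenzene | COc1cc(I)ccc1OCc1ccccc1
F3 | step 7 | 1-(benzyloxy)-4-{3-[(R)-[4-(benzyloxy)-3-methoxyphenyl][(S)-oxiran-2-yl]methoxy]prop-1-yn-1-yl}-2-methoxybenzene | COc1cc([C@@H](OCC#Cc2ccc(OCc3ccccc3)c(OC)c2)[C@@H]2CO2)ccc1OCc1ccccc1
F4 | step 7 | {(2S,3R)-2-[4-(benzyloxy)-3-methoxyphenyl]-4-[4-(benzyloxy)-3-methoxybenzylidene]tetrahydrofuran-3-yl}methanol (alkene geometry not fixed) | COc1cc([C@H]2OCC(=Cc3ccc(OCc4ccccc4)c(OC)c3)[C@@H]2CO)ccc1OCc1ccccc1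
F5 | step 7 | (3S,4R,5S)-5-[4-(benzyloxy)-3-methoxyphenyl]-3-{[4-(benzyloxy)-3-methoxyphenyl](hydroxy)methyl}-4-(hydroxymethyl)tetrahydrofuran-3-ol (benzylic carbinol not fixed) | COc1cc([C@H]2OC[C@](O)(C(O)c3ccc(OCc4ccccc4)c(OC)c3)[C@@H]2CO)ccc1OCc1ccccc1
F6 | step 7 | (1S,2R,5R,6S)-2,6-bis[4-(benzyloxy)-3-methoxyphenyl]-3,7-dioxabicyclo[3.3.0]octan-1-ol | COc1cc([C@H]2OC[C@]3(O)[C@@H](c4ccc(OCc5ccccc5)c(OC)c4)OC[C@H]23)ccc1OCc1ccccc1
F7 | step 2 | (S)-1-[4-(benzyloxy)-3-methoxyphenyl]prop-2-en-1-ol | COc1cc([C@@H](O)C=C)ccc1OCc1ccccc1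
F8 | step 2 | (R)-1-[4-(benzyloxy)-3-methoxyphenyl]prop-2-en-1-yl acetate | COc1cc([C@H](OC(C)=O)C=C)ccc1OCc1ccccc1
F9 | step 2 | (R)-[4-(benzyloxy)-3-methoxyphenyl][(R)-oxiran-2-yl]methanol | COc1cc([C@@H](O)[C@H]2CO2)ccc1OCc1ccccc1
F10 | step 5 | [4-(benzyloxy)-3-methoxyphenyl]acetyl chloride | COc1cc(CC(=O)Cl)ccc1OCc1ccccc1
F11 | step 5 | 1-[4-(benzyloxy)-3-methoxyphenyl]-3-diazopropan-2-one | COc1cc(CC(=O)C=[N+]=[N-])ccc1OCc1ccccc1
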